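**Retrosynthetic overview**
- The route rests on ring A (the 2-hydroxy-4-methoxy-6-propylbenzoyl ring: oxygen on C2 and C4, propyl on C6, carboxyl carbon on C1). This is an orsellinate-type ring, i.e. a folded C10 tetraketide whose acyl terminus is esterified by the C4 oxygen of ring B.
- Last two operations: cleavage of the ring-B tert-butyl ester, preceded by methylation of the non-chelated ring-A 4-hydroxyl.
- Key disconnection: the ring-A C1–C6 bond, made by aldol addition of C2 to the C7 ketone of an aryl 3,5,7-trioxodecanoate followed by dehydration. The hindered depside C–O bond therefore exists before ring A does.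
- The triketo aryl ester comes from an acylketene (thermolysis of a diketo-dioxinone built from trimethyldioxinone, acetyl chloride and butanoyl chloride) and the ring-B phenol tert-butyl 4-hydroxy-2-methoxy-6-pentylbenzoate, itself made from olivetol.
- Ring order: ring B is bought with olivetol; ring A is the only ring formed, in step 10.

Key step: step 10

Remark: the target has no stereocentre, stereoaxis or stereogenic double bond, so the SMILES describes one achiral compound and no stereocontrol is needed.

**Route**

Step 1
Reactants: 1 olivetol (5-pentylresorcinol)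
Product: 3 2,4-dihydroxy-6-pentylbenzaldehyde, via aryl iminium chloride 2 (not isolated)
Conditions: POCl3 (1.3 equiv), DMF, 0 °C → rt; then H2O, 50 °C
Reagents that add atoms: N,N-dimethylformamide CN(C)C=O; water O
Why: Vilsmeier–Haack formylation, in which the chloroiminium electrophile attacks the resorcinol para to one hydroxyl and ortho to the other (the usual site for 5-alkylresorcinols) and the iminium salt 2 is hydrolysed to the aldehyde on aqueous warming.

Step 2
Reactants: 3 2,4-dihydroxy-6-pentylbenzaldehyde
Product: 4 4-(benzyloxy)-2-hydroxy-6-pentylbenzaldehyde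
Conditions: BnBr (1.05 equiv), NaHCO3, MeCN, 80 °C
Reagents that add atoms: benzyl bromide BrCc1ccccc1
Why: Williamson etherification in which the 2-hydroxyl, hydrogen-bonded to the aldehyde and the less acidic of the two, stays protonated with the weak base, so only the 4-hydroxyl should be benzylated.

Step 3
Reactants: 4 4-(benzyloxy)-2-hydroxy-6-pentylbenzaldehyde
Product: 5 4-(benzyloxy)-2-methoxy-6-pentylbenzaldehyde
Conditions: MeI (3 equiv), K2CO3, DMF, 40 °C
Reagents that add atoms: iodomethane CI
Why: Williamson methylation of the remaining chelated phenol, which needs carbonate, a polar solvent and excess iodomethane but has no competing nucleophile.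

Step 4
Reactants: 5 4-(benzyloxy)-2-methoxy-6-pentylbenzaldehyde
Product: 6 4-(benzyloxy)-2-methoxy-6-pentylbenzoic acid
Conditions: NaClO2, NaH2PO4, 2-methyl-2-butene (excess), t-BuOH/H2O, 0 °C → rt
Reagents that add atoms: sodium chlorite [Na+].[O-]Cl=O
Why: Pinnick oxidation, in which chlorous acid converts the aldehyde into the acid without touching either ether and 2-methyl-2-butene removes hypochlorous acid before it can chlorinate the electron-rich ring.

Step 5
Reactants: 6 4-(benzyloxy)-2-methoxy-6-pentylbenzoic acid
Product: 7 tert-butyl 4-(benzyloxy)-2-methoxy-6-pentylbenzoate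
Conditions: t-BuOC(=NH)CCl3 (3 equiv), CH2Cl2/cyclohexane, rt
Reagents that add atoms: tert-butyl 2,2,2-trichloroacetimidate CC(C)(C)OC(=N)C(Cl)(Cl)Cl
Why: Trichloroacetimidate esterification, in which the acid protonates the imidate and the carboxylate oxygen captures the tert-butyl cation, so no nucleophile has to reach the carbonyl carbon flanked by two ortho substituents.

Step 6
Reactants: 7 tert-butyl 4-(benzyloxy)-2-methoxy-6-pentylbenzoate
Product: 8 tert-butyl 4-hydroxy-2-methoxy-6-pentylbenzoate
Conditions: H2 (1 atm), 10% Pd/C, EtOAc, rt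
Reagents that add atoms: none
Why: Catalytic hydrogenolysis cleaves the benzyl aryl ether, while the tert-butyl ester, the methyl ether and the arene are inert under these conditions.

Step 7
Reactants: 9 2,2,6-trimethyl-4H-1,3-dioxin-4-one; 10 acetyl chloride
Product: 12 2,2-dimethyl-6-(2-oxopropyl)-4H-1,3-dioxin-4-one, via lithium dienolate 11 (not isolated)
Conditions: 9 (2 equiv), LiHMDS (2 equiv), THF, −78 °C; AcCl (1 equiv), −78 °C; cold 1 M HCl
Reagents that add atoms: none
Why: Claisen-type γ-acylation of the lithium dienolate 11 at its exocyclic carbon; the product is more acidic than 9, so a second equivalent of 11 serves as base and half of 9 should be recovered.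

Step 8
Reactants: 12 2,2-dimethyl-6-(2-oxopropyl)-4H-1,3-dioxin-4-one; 13 butanoyl chloride
Product: 15 6-(2,4-dioxoheptyl)-2,2-dimethyl-4H-1,3-dioxin-4-one, via dilithium dienolate 14 (not isolated)
Conditions: 12 (2 equiv), LDA (4.2 equiv), THF, −78 °C; PrCOCl (1 equiv), −78 °C; cold 1 M HCl
Reagents that add atoms: none
Why: Claisen-type acylation of a β-dicarbonyl dianion, in which the terminal, less stabilised carbanion of 14 is the more nucleophilic site and takes up the butanoyl group, the excess dianion absorbing the proton of the acidic diketone product.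

Step 9
Reactants: 15 6-(2,4-dioxoheptyl)-2,2-dimethyl-4H-1,3-dioxin-4-one; 8 tert-butyl 4-hydroxy-2-methoxy-6-pentylbenzoate
Product: 17 tert-butyl 2-methoxy-6-pentyl-4-[(3,5,7-trioxodecanoyl)oxy]benzoate, via acylketene 16 (not isolated)
Conditions: 8 (1.1 equiv), PhMe (0.2 M), 110 °C, 1 h, N2 sweep (−acetone); evaporate, use crude (keto–enol mixture)
Reagents that add atoms: none
Why: Thermal retro-hetero-Diels–Alder fragmentation of the dioxinone releases acetone and the acylketene 16, and the phenol O–H of 8 adds across the ketene to give the aryl β-keto ester (the known route to aryl acetoacetates), a short reaction time and a concentrated solution favouring intermolecular capture over lactonisation of 16.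

Step 10
Reactants: 17 tert-butyl 2-methoxy-6-pentyl-4-[(3,5,7-trioxodecanoyl)oxy]benzoate
Product: 19 tert-butyl 4-[(2,4-dihydroxy-6-propylbenzoyl)oxy]-2-methoxy-6-pentylbenzoate, via cyclic aldol adduct 18 (not isolated)
Conditions: Et3N (1.5 equiv), CH2Cl2, −20 → 0 °C; cold aq. citric acid wash; then p-TsOH·H2O (10 mol%), MgSO4, CH2Cl2, rt
Reagents that add atoms: none
Why: Proposed new method: Et3N reversibly deprotonates the doubly activated methylenes of 17 (C2, C4 and C6 are of similar acidity, the aryloxy group raising that of C2 towards that of the diketone sites), and of the enolates formed only the C1–C3 β-keto-ester enolate can reach a ketone through a six-membered transition state, so its C2 carbon adds to the C7 ketone (6-(enolendo)-exo-trig aldol) to form the ring-A C1–C6 bond and the carbinol 18, after which catalytic TsOH dehydrates the tertiary carbinol and the two remaining ketones enolise, aromatisation making the sequence irreversible. The closest known reaction type is the amine- or carbonate-mediated aldol cyclo-aromatisation of alkyl 3,5,7-trioxoalkanoates derived from diketo-dioxinones to 6-alkyl-2,4-dihydroxybenzoates, which is not established for an aryl ester. Ring A is the only ring closed (a six-membered carbocycle, C2 onto C7) and no stereocentre remains, the two of 18 being erased on aromatisation. The step needs mode selectivity: aldol C2→C7 must win over Claisen closure C6→C1, over lactonisation of the C5 enol oxygen onto C1 (both expel the ring-B aryloxide) and over E1cB loss of that aryloxide from the C2 enolate. This is secured in four ways: in the reacting C2 enolate the ester carbonyl is part of the enolate and so is not electrophilic; the ring-B aryloxide is only a moderate leaving group because its ester is twisted out of conjugation by two ortho substituents; no chelating metal is present to activate C1 (metal alkoxides are what favour the Claisen mode); and in aprotic CH2Cl2 at −20 to 0 °C any acylketene formed by E1cB should be recaptured by the ion-paired aryloxide, while the catalytic acid phase is mild enough to leave the tert-butyl ester intact.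

Step 11
Reactants: 19 tert-butyl 4-[(2,4-dihydroxy-6-propylbenzoyl)oxy]-2-methoxy-6-pentylbenzoate
Product: 20 tert-butyl 4-[(2-hydroxy-4-methoxy-6-propylbenzoyl)oxy]-2-methoxy-6-pentylbenzoate
Conditions: MeI (1.1 equiv), K2CO3 (1.1 equiv), acetone, rt
Reagents that add atoms: iodomethane CI
Why: Selective Williamson methylation, in which the ring-A 4-hydroxyl (para to the ester carbonyl, not hydrogen-bonded) is the more acidic and nucleophilic one while the 2-hydroxyl is chelated to the depside carbonyl, as is usual for 2,4-dihydroxybenzoates, and the hindered aryl ester should survive carbonate in dry acetone.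

Step 12
Reactants: 20 tert-butyl 4-[(2-hydroxy-4-methoxy-6-propylbenzoyl)oxy]-2-methoxy-6-pentylbenzoate
Product: 21 4-[(2-hydroxy-4-methoxy-6-propylbenzoyl)oxy]-2-methoxy-6-pentylbenzoic acid (target)
Conditions: TFA/CH2Cl2 (1:4), Et3SiH (3 equiv), 0 °C → rt
Reagents that add atoms: none
Why: Acidolysis of the tert-butyl ester by alkyl–oxygen cleavage, with triethylsilane reducing the tert-butyl cation to isobutane so that it cannot alkylate the activated rings, while the depside ester and the aryl methyl ethers are stable to TFA.

**Compound list**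
1 | olivetol (5-pentylresorcinol) | CCCCCc1cc(O)cc(O)c1 | starting material
2 | (2,4-dihydroxy-6-pentylbenzylidene)dimethyliminium chloride | CCCCCc1cc(O)cc(O)c1C=[N+](C)C.[Cl-] | intermediate
3 | 2,4-dihydroxy-6-pentylbenzaldehyde | CCCCCc1cc(O)cc(O)c1C=O | intermediate
4 | 4-(benzyloxy)-2-hydroxy-6-pentylbenzaldehyde | CCCCCc1cc(OCc2ccccc2)cc(O)c1C=O | intermediate
5 | 4-(benzyloxy)-2-methoxy-6-pentylbenzaldehyde | CCCCCc1cc(OCc2ccccc2)cc(OC)c1C=O | intermediate
6 | 4-(benzyloxy)-2-methoxy-6-pentylbenzoic acid | CCCCCc1cc(OCc2ccccc2)cc(OC)c1C(=O)O | intermediate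
7 | tert-butyl 4-(benzyloxy)-2-methoxy-6-pentylbenzoate | CCCCCc1cc(OCc2ccccc2)cc(OC)c1C(=O)OC(C)(C)C | intermediate
8 | tert-butyl 4-hydroxy-2-methoxy-6-pentylbenzoate | CCCCCc1cc(O)cc(OC)c1C(=O)OC(C)(C)C | intermediate
9 | 2,2,6-trimethyl-4H-1,3-dioxin-4-one | CC1=CC(=O)OC(C)(C)O1 | starting material
10 | acetyl chloride | CC(=O)Cl | starting material
11 | lithium dienolate of 9 (lithium 2,2-dimethyl-6-methylidene-6H-1,3-dioxin-4-olate) | [Li+].C=C1C=C([O-])OC(C)(C)O1 | intermediate
12 | 2,2-dimethyl-6-(2-oxopropyl)-4H-1,3-dioxin-4-one | CC(=O)CC1=CC(=O)OC(C)(C)O1 | intermediate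
13 | butanoyl chloride | CCCC(=O)Cl | starting material
14 | dilithium dienolate (dianion) of 12 | [Li+].[Li+].C=C([O-])C=C1C=C([O-])OC(C)(C)O1 | intermediate
15 | 6-(2,4-dioxoheptyl)-2,2-dimethyl-4H-1,3-dioxin-4-one | CCCC(=O)CC(=O)CC1=CC(=O)OC(C)(C)O1 | intermediate
16 | 3,5,7-trioxodec-1-en-1-one (acylketene) | CCCC(=O)CC(=O)CC(=O)C=C=O | intermediate
17 | tert-butyl 2-methoxy-6-pentyl-4-[(3,5,7-trioxodecanoyl)oxy]benzoate | CCCCCc1cc(OC(=O)CC(=O)CC(=O)CC(=O)CCC)cc(OC)c1C(=O)OC(C)(C)C | intermediate
18 | tert-butyl 4-[(2-hydroxy-4,6-dioxo-2-propylcyclohexane-1-carbonyl)oxy]-2-methoxy-6-pentylbenzoate (diastereomer mixture, stereocentres transient) | CCCCCc1cc(OC(=O)C2C(=O)CC(=O)CC2(O)CCC)cc(OC)c1C(=O)OC(C)(C)C | intermediate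
19 | tert-butyl 4-[(2,4-dihydroxy-6-propylbenzoyl)oxy]-2-methoxy-6-pentylbenzoate | CCCCCc1cc(OC(=O)c2c(O)cc(O)cc2CCC)cc(OC)c1C(=O)OC(C)(C)C | intermediate
20 | tert-butyl 4-[(2-hydroxy-4-methoxy-6-propylbenzoyl)oxy]-2-methoxy-6-pentylbenzoate | CCCCCc1cc(OC(=O)c2c(O)cc(OC)cc2CCC)cc(OC)c1C(=O)OC(C)(C)C | intermediate
21 | 4-[(2-hydroxy-4-methoxy-6-propylbenzoyl)oxy]-2-methoxy-6-pentylbenzoic acid | CCCCCc1cc(OC(=O)c2c(O)cc(OC)cc2CCC)cc(OC)c1C(=O)O | target

**Step count**
Total: 12 steps. Longest linear sequence: 10 steps (steps 1–6, then 9–12, from olivetol); the dioxinone branch (steps 7–8) joins at step 9.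

**Steps most likely to fail**

1. Step 10 (proposed new method). What may go wrong: expulsion of the ring-B aryloxide by Claisen closure, lactonisation or E1cB ketene formation outruns the aldol closure, or the tert-butyl ester is lost during the acid phase. The fallback uses known chemistry, sets out from 15 and comes back at 19. Thermolysis of 15 in toluene with allyl alcohol should give allyl 3,5,7-trioxodecanoate F1 by way of 16. Base-mediated aldol cyclisation and acid dehydration, established for alkyl esters, should give allyl 2,4-dihydroxy-6-propylbenzoate F2. Double benzylation (BnBr, K2CO3, DMF) should give allyl 2,4-bis(benzyloxy)-6-propylbenzoate F3, and Pd(PPh3)4 with morpholine should free 2,4-bis(benzyloxy)-6-propylbenzoic acid F4. Steglich-type coupling with phenol 8 (DCC, DMAP, CH2Cl2) should give tert-butyl 4-{[2,4-bis(benzyloxy)-6-propylbenzoyl]oxy}-2-methoxy-6-pentylbenzoate F5, and hydrogenolysis (H2, Pd/C) of both benzyl ethers returns to the route at 19.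

2. Step 9. What may go wrong: intramolecular O-acylation of the acylketene by its own C5 enol (pyranone formation), or thermal re-formation of the ketene from the product, outpaces capture by the weakly nucleophilic phenol. The fallback sets out from 15 and comes back at 20, bypassing the free triketide. Without a trapping agent, Et3N in CH2Cl2 should cyclo-aromatise 15 with the dioxinone ring intact to 7-hydroxy-2,2-dimethyl-5-propyl-4H-1,3-benzodioxin-4-one F6. Methylation (MeI, K2CO3, acetone) should give 7-methoxy-2,2-dimethyl-5-propyl-4H-1,3-benzodioxin-4-one F7. Irradiation (about 300 nm, CH2Cl2) in the presence of 8 should expel acetone to give the quinoketene 3-methoxy-6-(oxomethylidene)-5-propylcyclohexa-2,4-dien-1-one F8, whose capture by the phenol O–H of 8 gives 20 directly. This photochemical acylation is established for hindered alcohols and is extended here to a phenol.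

3. Step 8. What may go wrong: proton transfer from the acidic diketone product to the dianion, together with O-acylation or double acylation by the acid chloride, erodes conversion. The fallback sets out from 12 and comes back at 15, replacing acylation by aldol addition and oxidation. The dianion 14 is added to butanal at −78 °C to give racemic 6-(4-hydroxy-2-oxoheptyl)-2,2-dimethyl-4H-1,3-dioxin-4-one F9, whose aldolate cannot quench further dianion. Dess–Martin oxidation of the secondary alcohol then returns to the route at 15.

**Further compounds**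
F1 | step 10 | allyl 3,5,7-trioxodecanoate | C=CCOC(=O)CC(=O)CC(=O)CC(=O)CCC
F2 | step 10 | allyl 2,4-dihydroxy-6-propylbenzoate | C=CCOC(=O)c1c(O)cc(O)cc1CCC
F3 | step 10 | allyl 2,4-bis(benzyloxy)-6-propylbenzoate | C=CCOC(=O)c1c(OCc2ccccc2)cc(OCc2ccccc2)cc1CCC
F4 | step 10 | 2,4-bis(benzyloxy)-6-propylbenzoic acid | OC(=O)c1c(OCc2ccccc2)cc(OCc2ccccc2)cc1CCC
F5 | step 10 | tert-butyl 4-{[2,4-bis(benzyloxy)-6-propylbenzoyl]oxy}-2-methoxy-6-pentylbenzoate | CCCCCc1cc(OC(=O)c2c(OCc3ccccc3)cc(OCc3ccccc3)cc2CCC)cc(OC)c1C(=O)OC(C)(C)C
F6 | step 9 | 7-hydroxy-2,2-dimethyl-5-propyl-4H-1,3-benzodioxin-4-one | CCCc1cc(O)cc2OC(C)(C)OC(=O)c12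
F7 | step 9 | 7-methoxy-2,2-dimethyl-5-propyl-4H-1,3-benzodioxin-4-one | CCCc1cc(OC)cc2OC(C)(C)OC(=O)c12
F8 | step 9 | 3-methoxy-6-(oxomethylidene)-5-propylcyclohexa-2,4-dien-1-one | CCCC1=CC(OC)=CC(=O)C1=C=O
F9 | step 8 | 6-(4-hydroxy-2-oxoheptyl)-2,2-dimethyl-4H-1,3-dioxin-4-one (racemic) | CCCC(O)CC(=O)CC1=CC(=O)OC(C)(C)O1
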